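The phloroglucinol ring is not coupled to the terpene but grown on it. The disconnection is the aryl bond C1′–C2′: aryl carbons C2′–C6′, with their oxygens on C2′, C4′ and C6′, are the five ring carbons of a 4-hydroxy-2-pyranone, and C1′ is its exocyclic CH2 on benzylic Cα. In one operation methoxide opens the lactone to a 3,5-dioxo ester, a Claisen closure C1′→C2′ follows and enolisation delivers the aromatic ring; no stereocentre is touched. The precursor, pyranone 27, already carries the complete eudesmane diol (rings A and B) and Cα, built from (R)-α-terpineol by a chiral-imine Robinson annulation and an A(1,3)-controlled cuprate addition. A double ortho-formylation ends the route.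

Key step: step 16

Remark on the chemistry: eudesmane numbering is used (C1 carries Cα, C4 is the ring carbinol, C5 and C10 are the ring fusion, C7 carries the 2-hydroxypropan-2-yl group, β is the face of the C10 methyl); no error was found in the given structures (Cα keeps its geometry from 27 to 30 although its descriptor changes from R to S), the closure of step 16 is more exactly 6-(enolendo)-exo-trig, and ethyl (E)-4-chloro-4-oxobut-2-enoate is assumed to be purchasable.

Step 1
Reactants: 1 (R)-α-terpineol
Product: 3 (1R,2R,5R)-5-(2-hydroxypropan-2-yl)-2-methylcyclohexan-1-ol, via alkylborane 2 (not isolated)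
Conditions: BH3·THF, THF, 0 to 25 °C; then NaOH, H2O2, H2O, 0 to 40 °C
Reagents that add atoms: hydrogen peroxide, OO
Why: Hydroboration–oxidation adds H and OH syn and anti-Markovnikov, so OH goes to the unsubstituted alkene carbon (future C5) trans to the methyl group; both new centres are temporary (the carbinol is oxidised in step 2, the methyl-bearing carbon is re-formed in step 4), so the face isomer behaves alike, and C7 comes from 1 untouched.

Step 2
Reactants: 3 (1R,2R,5R)-5-(2-hydroxypropan-2-yl)-2-methylcyclohexan-1-ol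
Product: 4 (2R,5R)-5-(2-hydroxypropan-2-yl)-2-methylcyclohexan-1-one
Conditions: TEMPO (cat.), KBr (cat.), NaOCl, NaHCO3, CH2Cl2–H2O, 0 °C
Reagents that add atoms: none
Why: TEMPO-catalysed hypochlorite oxidation turns the secondary alcohol into the ketone while the tertiary alcohol cannot react; the α-methyl centre settles equatorial but is erased anyway by enamine formation in step 4.

Step 3
Reactants: 5 ethyl (E)-4-chloro-4-oxobut-2-enoate
Product: 6 ethyl (E)-4-oxohex-2-enoate
Conditions: Et2Zn (0.6 equiv), Pd(PPh3)4 (2 mol %), THF, 0 °C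
Reagents that add atoms: diethylzinc, CC[Zn]CC
Why: Negishi acylation, in which zerovalent palladium inserts into the acyl chloride and takes an ethyl group from zinc faster than the organozinc adds to the electron-poor alkene, whose E geometry is kept.

Step 4
Reactants: 4 (2R,5R)-5-(2-hydroxypropan-2-yl)-2-methylcyclohexan-1-one; 6 ethyl (E)-4-oxohex-2-enoate
Product: 9 ethyl (2R)-2-[(1S,4R)-4-(2-hydroxypropan-2-yl)-1-methyl-2-oxocyclohexyl]-4-oxohexanoate, via imine 7 (not isolated), via adduct imine 8 (not isolated)
Conditions: (R)-PhCH(CH3)NH2, TsOH (cat.), PhMe, reflux (−H2O); then 6, THF, 25 to 40 °C; then 20% aq. AcOH, 25 °C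
Reagents that add atoms: water, O
Why: Asymmetric Michael reaction of a chiral imine (aza-ene type), in which the more substituted secondary enamine tautomer of 7 attacks the carbon of 6 that is β to the ketone (the stronger activator) through a compact chair-like transition state with the ketone endo; the (R)-1-phenylethyl group shields one enamine face so that C10 forms with the natural configuration (auxiliary control, as in the same annulation with ethyl vinyl ketone), and the E geometry of 6 puts CO2Et exo and therefore cis to the C10 methyl at C1 (as with crotonate-type acceptors).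

Step 5
Reactants: 9 ethyl (2R)-2-[(1S,4R)-4-(2-hydroxypropan-2-yl)-1-methyl-2-oxocyclohexyl]-4-oxohexanoate
Product: 11 ethyl 11-hydroxy-3-oxoeudesm-4-ene-1β-carboxylate, via ketol 10 (not isolated)
Conditions: NaOEt (0.3 equiv), EtOH, 0 to 25 °C
Reagents that add atoms: none
Why: Second half of a Robinson annulation, in which the ethyl ketone methylene (C4) adds to the ring ketone (C5) and E1cB dehydration gives the 4-methyl-Δ4-3-ketone; catalytic ethoxide at room temperature is too mild to epimerise the ester-bearing C1.

Step 6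
Reactants: 11 ethyl 11-hydroxy-3-oxoeudesm-4-ene-1β-carboxylate
Product: 12 ethyl 3β,11-dihydroxyeudesm-4-ene-1β-carboxylate
Conditions: NaBH4, CeCl3·7H2O, MeOH, −20 °C
Reagents that add atoms: none
Why: Luche reduction, a cerium-assisted 1,2-reduction in which hydride arrives axially on the α face (anti to the C10 methyl) and sets C3 as the 3β alcohol, the ester being left alone.

Step 7
Reactants: 12 ethyl 3β,11-dihydroxyeudesm-4-ene-1β-carboxylate
Product: 15 ethyl 11-hydroxy-5α-eudesm-3-ene-1β-carboxylate, via sulfonylhydrazine 13 (not isolated), via allylic diazene 14 (not isolated)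
Conditions: 2-nitrobenzenesulfonylhydrazide, PPh3, DEAD, N-methylmorpholine, −30 to 25 °C
Reagents that add atoms: none
Why: Reductive 1,3-transposition of an allylic alcohol, in which Mitsunobu displacement by the sulfonylhydrazide inverts C3 (3α-N), sulfinic acid is lost and the allylic diazene expels N2 in a retro-ene reaction that hands hydrogen to C5 on the face of the C–N bond (α); the trans ring fusion (5α-H) is thus set by the C3 configuration and the alkene ends as Δ3.

Step 8
Reactants: 15 ethyl 11-hydroxy-5α-eudesm-3-ene-1β-carboxylate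
Product: 16 ethyl 3α,4α-epoxy-11-hydroxy-5α-eudesmane-1β-carboxylate
Conditions: mCPBA, NaHCO3, CH2Cl2, 0 °C
Reagents that add atoms: mCPBA, O=C(OO)c1cccc(Cl)c1
Why: Prilezhaev epoxidation of the trisubstituted alkene from the α face, the β face being screened by the axial C10 methyl and the 1β ester being equatorial and remote, which fixes C4 with oxygen α and methyl β.

Step 9
Reactants: 16 ethyl 3α,4α-epoxy-11-hydroxy-5α-eudesmane-1β-carboxylate
Product: 17 1β-(hydroxymethyl)-5α-eudesmane-4α,11-diol
Conditions: LiAlH4, THF, 0 to 65 °C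
Reagents that add atoms: none
Why: Hydride reduction, in which LiAlH4 opens the trisubstituted epoxide by SN2 attack at the secondary carbon C3 (the tertiary 4α-alcohol keeps its configuration) and reduces the ester to the primary alcohol.

Step 10
Reactants: 17 1β-(hydroxymethyl)-5α-eudesmane-4α,11-diol
Product: 18 4α,11-dihydroxy-5α-eudesmane-1β-carbaldehyde
Conditions: TEMPO (cat.), PhI(OAc)2, CH2Cl2, 25 °C
Reagents that add atoms: none
Why: TEMPO/PhI(OAc)2 oxidation is selective for the primary alcohol (tertiary alcohols cannot be oxidised) and its neutral conditions do not epimerise the α-branched aldehyde at C1.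

Step 11
Reactants: 18 4α,11-dihydroxy-5α-eudesmane-1β-carbaldehyde; 19 dimethyl malonate
Product: 20 dimethyl 2-[(4α,11-dihydroxy-5α-eudesman-1β-yl)methylidene]propanedioate
Conditions: piperidine (cat.), AcOH (cat.), PhMe, 4 Å sieves, 50 °C
Reagents that add atoms: none
Why: Knoevenagel condensation through the piperidinium iminium, in which the equatorial aldehyde condenses without change at C1 and the free tertiary alcohols are inert.

Step 12
Reactants: 20 dimethyl 2-[(4α,11-dihydroxy-5α-eudesman-1β-yl)methylidene]propanedioate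
Product: 21 dimethyl 2-[1-(4α,11-dihydroxy-5α-eudesman-1β-yl)-3-methylbutyl]propanedioate
Conditions: i-BuMgCl (4 equiv), CuBr·SMe2 (20 mol %), THF, −40 to 0 °C; aq. NH4Cl
Reagents that add atoms: isobutylmagnesium chloride, CC(C)C[Mg]Cl
Why: Copper-catalysed conjugate addition to an alkylidene malonate, in which A(1,3) strain with the cis ester holds the C1–H bond in the alkene plane so that isobutyl enters at Cα anti to the quaternary C10 (on the C2 side) and gives the Cα configuration of 30; the extra Grignard reagent only turns the two alcohols into alkoxides.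

Step 13
Reactants: 21 dimethyl 2-[1-(4α,11-dihydroxy-5α-eudesman-1β-yl)-3-methylbutyl]propanedioate
Product: 23 3-(4α,11-dihydroxy-5α-eudesman-1β-yl)-5-methylhexanoic acid, via malonic acid 22 (not isolated)
Conditions: KOH, EtOH–H2O, 85 °C; 1 M HCl to pH 2, 0 °C; then pyridine, 110 °C
Reagents that add atoms: potassium hydroxide, [K+].[OH-]
Why: Saponification of both esters followed by thermal decarboxylation of the malonic acid through its six-membered cyclic transition state; Cα is not enolisable and the tertiary alcohols tolerate hydroxide and brief cold acidification.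

Step 14
Reactants: 23 3-(4α,11-dihydroxy-5α-eudesman-1β-yl)-5-methylhexanoic acid; 24 methyl acetoacetate
Product: 26 methyl 7-(4α,11-dihydroxy-5α-eudesman-1β-yl)-9-methyl-3,5-dioxodecanoate, via acyl imidazole 25 (not isolated)
Conditions: CDI, THF, 25 °C; then 24 (3.5 equiv), LiN(iPr)2 (7 equiv), THF, −78 to 0 °C; aq. NH4Cl
Reagents that add atoms: none
Why: Crossed Claisen condensation, in which the terminal carbon of the methyl acetoacetate dianion is acylated by the acyl imidazole to build the 3,5-dioxo ester chain; surplus dianion absorbs the two hydroxyl protons and the acidic product.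

Step 15
Reactants: 26 methyl 7-(4α,11-dihydroxy-5α-eudesman-1β-yl)-9-methyl-3,5-dioxodecanoate
Product: 27 6-[2-(4α,11-dihydroxy-5α-eudesman-1β-yl)-4-methylpentyl]-4-hydroxy-2H-pyran-2-one
Conditions: DBU, PhMe, 80 °C; then 1 M HCl, 0 °C
Reagents that add atoms: none
Why: Base-promoted lactonisation, in which the enol oxygen of the 5-ketone acylates on the methyl ester (6-exo-trig, loss of methanol) to give the crystalline 4-hydroxy-2-pyranone, the storable form in which the chain is purified before the ring transformation.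

Step 16
Reactants: 27 6-[2-(4α,11-dihydroxy-5α-eudesman-1β-yl)-4-methylpentyl]-4-hydroxy-2H-pyran-2-one
Product: 28 2-[1-(4α,11-dihydroxy-5α-eudesman-1β-yl)-3-methylbutyl]benzene-1,3,5-triol, via dioxo ester 26 (not isolated)
Conditions: Mg(OMe)2 (8 equiv), MeOH, 65 °C; then NaOMe (4 equiv), sealed tube, 150 °C; 1 M HCl, 0 °C
Reagents that add atoms: none
Why: Proposed new method: Mg(OMe)2 adds methoxide to the lactone carbonyl C2′ of the magnesium pyranolate and acyl–oxygen cleavage gives the chelated methyl 3,5-dioxoalkanoate 26 (an opening known for 6-alkyl-4-hydroxy-2-pyranones); on heating with extra NaOMe the C6′ ketone enolises toward C1′, C1′ attacks the ester carbon C2′, methoxide leaves and the cyclohexane-1,3,5-trione tautomerises to the phloroglucinolate. The closest known reaction type is the biomimetic Claisen cyclisation of 3,5,7-trioxo esters or their pyranones to acylphloroglucinols under Mg(OMe)2 or KOH, where the attacking methylene lies between two carbonyl groups, whereas here one carbonyl activates it. The single ring (C1′–C6′) closes in the 6-(enolendo)-exo-trig mode. No stereocentre is formed and Cα, which has no acidic hydrogen, keeps its configuration. The step needs C-acylation at C1′ to beat O-acylation (return to 27) and retro-Claisen cleavage: relactonisation is reversible under methoxide, magnesium chelation keeps the 1,3-dicarbonyl units enolised and shielded, a 3,5-dioxo ester has no six-membered aldol alternative, and aromatisation removes the product irreversibly; the diol is left unprotected because its alkoxides are inert here.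

Step 17
Reactants: 28 2-[1-(4α,11-dihydroxy-5α-eudesman-1β-yl)-3-methylbutyl]benzene-1,3,5-triol
Product: 30 target, via monoaldehyde 29 (not isolated)
Conditions: MgCl2 (6 equiv), Et3N (12 equiv), (CH2O)n (20 equiv), THF, 66 °C; 1 M HCl, 0 °C
Reagents that add atoms: paraformaldehyde (as formaldehyde), C=O
Why: Magnesium-mediated ortho-formylation of phenols, in which each magnesium phenoxide delivers formaldehyde to its ortho carbon and hydride transfer to a second formaldehyde turns the hydroxymethyl group into the aldehyde, first at C3′ and then at C5′ (the only free ring positions), under basic conditions that spare the tertiary alcohols.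

Compound list
1 | (R)-α-terpineol | CC1=CC[C@H](C(C)(C)O)CC1 | starting material
2 | alkylborane from 1 (boron on the former =CH carbon, trans to methyl) | C[C@@H]1CC[C@@H](C(C)(C)O)C[C@H]1B | intermediate
3 | (1R,2R,5R)-5-(2-hydroxypropan-2-yl)-2-methylcyclohexan-1-ol | C[C@@H]1CC[C@@H](C(C)(C)O)C[C@H]1O | intermediate
4 | (2R,5R)-5-(2-hydroxypropan-2-yl)-2-methylcyclohexan-1-one | C[C@@H]1CC[C@@H](C(C)(C)O)CC1=O | intermediate
5 | ethyl (E)-4-chloro-4-oxobut-2-enoate | CCOC(=O)/C=C/C(Cl)=O | starting material
6 | ethyl (E)-4-oxohex-2-enoate | CCOC(=O)/C=C/C(=O)CC | intermediate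
7 | N-[(R)-1-phenylethyl]imine of 4 | C[C@@H]1CC[C@@H](C(C)(C)O)CC1=N[C@H](C)c1ccccc1 | intermediate
8 | N-[(R)-1-phenylethyl]imine of 9 | CCC(=O)C[C@@H](C(=O)OCC)[C@]1(C)CC[C@@H](C(C)(C)O)CC1=N[C@H](C)c1ccccc1 | intermediate
9 | ethyl (2R)-2-[(1S,4R)-4-(2-hydroxypropan-2-yl)-1-methyl-2-oxocyclohexyl]-4-oxohexanoate | CCC(=O)C[C@@H](C(=O)OCC)[C@]1(C)CC[C@@H](C(C)(C)O)CC1=O | intermediate
10 | ethyl 5,11-dihydroxy-3-oxoeudesmane-1β-carboxylate (ketol, C4 and C5 mixed) | CCOC(=O)[C@@H]1CC(=O)C(C)C2(O)C[C@H](C(C)(C)O)CC[C@]21C | intermediate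
11 | ethyl 11-hydroxy-3-oxoeudesm-4-ene-1β-carboxylate | CCOC(=O)[C@@H]1CC(=O)C(C)=C2C[C@H](C(C)(C)O)CC[C@]21C | intermediate
12 | ethyl 3β,11-dihydroxyeudesm-4-ene-1β-carboxylate | CCOC(=O)[C@@H]1C[C@H](O)C(C)=C2C[C@H](C(C)(C)O)CC[C@]21C | intermediate
13 | ethyl 11-hydroxy-3α-[1-(2-nitrophenylsulfonyl)hydrazinyl]eudesm-4-ene-1β-carboxylate | CCOC(=O)[C@@H]1C[C@@H](N(N)S(=O)(=O)c3ccccc3[N+](=O)[O-])C(C)=C2C[C@H](C(C)(C)O)CC[C@]21C | intermediate
14 | ethyl 3α-diazenyl-11-hydroxyeudesm-4-ene-1β-carboxylate | CCOC(=O)[C@@H]1C[C@@H](N=N)C(C)=C2C[C@H](C(C)(C)O)CC[C@]21C | intermediate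
15 | ethyl 11-hydroxy-5α-eudesm-3-ene-1β-carboxylate | CCOC(=O)[C@@H]1CC=C(C)[C@@H]2C[C@H](C(C)(C)O)CC[C@]21C | intermediate
16 | ethyl 3α,4α-epoxy-11-hydroxy-5α-eudesmane-1β-carboxylate | CCOC(=O)[C@@H]1C[C@H]2O[C@@]2(C)[C@@H]3C[C@H](C(C)(C)O)CC[C@]31C | intermediate
17 | 1β-(hydroxymethyl)-5α-eudesmane-4α,11-diol | OC[C@@H]1CC[C@@](C)(O)[C@@H]2C[C@H](C(C)(C)O)CC[C@]21C | intermediate
18 | 4α,11-dihydroxy-5α-eudesmane-1β-carbaldehyde | O=C[C@@H]1CC[C@@](C)(O)[C@@H]2C[C@H](C(C)(C)O)CC[C@]21C | intermediate
19 | dimethyl malonate | COC(=O)CC(=O)OC | starting material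
20 | dimethyl 2-[(4α,11-dihydroxy-5α-eudesman-1β-yl)methylidene]propanedioate | COC(=O)C(C(=O)OC)=C[C@@H]1CC[C@@](C)(O)[C@@H]2C[C@H](C(C)(C)O)CC[C@]21C | intermediate
21 | dimethyl 2-[1-(4α,11-dihydroxy-5α-eudesman-1β-yl)-3-methylbutyl]propanedioate (Cα as in 30) | CC(C)C[C@H](C(C(=O)OC)C(=O)OC)[C@@H]1CC[C@@](C)(O)[C@@H]2C[C@H](C(C)(C)O)CC[C@]21C | intermediate
22 | 2-[1-(4α,11-dihydroxy-5α-eudesman-1β-yl)-3-methylbutyl]propanedioic acid | CC(C)C[C@H](C(C(=O)O)C(=O)O)[C@@H]1CC[C@@](C)(O)[C@@H]2C[C@H](C(C)(C)O)CC[C@]21C | intermediate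
23 | 3-(4α,11-dihydroxy-5α-eudesman-1β-yl)-5-methylhexanoic acid | CC(C)C[C@H](CC(=O)O)[C@@H]1CC[C@@](C)(O)[C@@H]2C[C@H](C(C)(C)O)CC[C@]21C | intermediate
24 | methyl acetoacetate | CC(=O)CC(=O)OC | starting material
25 | N-acylimidazole of 23 | CC(C)C[C@H](CC(=O)n1ccnc1)[C@@H]1CC[C@@](C)(O)[C@@H]2C[C@H](C(C)(C)O)CC[C@]21C | intermediate
26 | methyl 7-(4α,11-dihydroxy-5α-eudesman-1β-yl)-9-methyl-3,5-dioxodecanoate | CC(C)C[C@H](CC(=O)CC(=O)CC(=O)OC)[C@@H]1CC[C@@](C)(O)[C@@H]2C[C@H](C(C)(C)O)CC[C@]21C | intermediate
27 | 6-[2-(4α,11-dihydroxy-5α-eudesman-1β-yl)-4-methylpentyl]-4-hydroxy-2H-pyran-2-one | CC(C)C[C@H](Cc1cc(O)cc(=O)o1)[C@@H]1CC[C@@](C)(O)[C@@H]2C[C@H](C(C)(C)O)CC[C@]21C | intermediate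
28 | 2-[1-(4α,11-dihydroxy-5α-eudesman-1β-yl)-3-methylbutyl]benzene-1,3,5-triol | CC(C)C[C@H](c1c(O)cc(O)cc1O)[C@@H]1CC[C@@](C)(O)[C@@H]2C[C@H](C(C)(C)O)CC[C@]21C | intermediate
29 | 3′-monoaldehyde of 28 | CC(C)C[C@H](c1c(O)cc(O)c(C=O)c1O)[C@@H]1CC[C@@](C)(O)[C@@H]2C[C@H](C(C)(C)O)CC[C@]21C | intermediate
30 | target | CC(C)C[C@H](c1c(O)c(C=O)c(O)c(C=O)c1O)[C@@H]1CC[C@@](C)(O)[C@@H]2C[C@H](C(C)(C)O)CC[C@]21C | target

Total step count: 17. Longest linear sequence: 16 steps (steps 1, 2 and 4 to 17, from 1); step 3 is a one-step side branch.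

Steps most likely to fail

1. Step 16 (the labelled step). Enolisation toward C1′ may be too slow, so that methoxide cleaves the 1,3-dicarbonyl units (retro-Claisen) or the chain only returns to 27. The fallback uses known reactions and introduces the aryl ring as a nucleophile instead of growing it; it sets out from 18 and comes back at 28. 2-Bromo-1,3,5-tris(benzyloxy)benzene is treated with n-BuLi (THF, −78 °C) to give 2,4,6-tris(benzyloxy)phenyllithium F1, which is added in excess to 18 to give the benzylic alcohol F2 (either carbinol epimer serves). BF3·OEt2 (cat.) and 2-methylallyltrimethylsilane in CH2Cl2 at −78 °C ionise the trialkoxybenzylic alcohol, and the allylsilane captures the cation (Hosomi–Sakurai type) anti to C10 under the same A(1,3) control as in step 12, giving the 2-methylallyl tribenzyl ether F3. Hydrogenation (H2, Pd/C, EtOAc–MeOH) saturates the alkene to the isobutyl group and removes the three benzyl groups, which gives 28.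

2. Step 4. The acceptor may approach in the open (exo) arrangement, or ethoxide may epimerise the ester-bearing carbon in step 5, so that C1 is not obtained as one epimer. The fallback sets this centre by hydrogenation instead of by the Michael transition state; it sets out from 11 containing its C1 epimer, the 1α-carboxylate F4, and comes back at 11. IBX in DMSO at 75 °C dehydrogenates both epimers across C1–C2 to the single cross-conjugated dienone ester F5. H2 over Pd/C in EtOAc then adds to the less substituted, doubly activated C1=C2 bond from the α face (anti to the C10 methyl) and returns 11 alone.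

3. Step 7. Mitsunobu displacement at the hindered allylic carbon C3 may be slower than decomposition of the sulfonylhydrazide, or elimination to a diene may compete. The fallback delivers the hydride from palladium instead of from a diazene; it sets out from 12 and comes back at 15. The secondary alcohol is formylated (HCO2H, DCC, DMAP (cat.), CH2Cl2) to the 3β-formate F6. Pd(OAc)2 with PBu3 in dioxane at 25 °C ionises the allylic formate with inversion (palladium on the α face), CO2 is lost and the hydride passes from palladium to C5 on the α face, which gives 15 with the trans ring fusion.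

Further compounds
F1 | step 16 | 2,4,6-tris(benzyloxy)phenyllithium | [Li]c1c(OCc2ccccc2)cc(OCc2ccccc2)cc1OCc1ccccc1
F2 | step 16 | [2,4,6-tris(benzyloxy)phenyl](4α,11-dihydroxy-5α-eudesman-1β-yl)methanol | OC(c3c(OCc4ccccc4)cc(OCc4ccccc4)cc3OCc3ccccc3)[C@@H]1CC[C@@](C)(O)[C@@H]2C[C@H](C(C)(C)O)CC[C@]21C
F3 | step 16 | 1β-{1-[2,4,6-tris(benzyloxy)phenyl]-3-methylbut-3-enyl}-5α-eudesmane-4α,11-diol (Cα as in 30) | C=C(C)C[C@H](c3c(OCc4ccccc4)cc(OCc4ccccc4)cc3OCc3ccccc3)[C@@H]1CC[C@@](C)(O)[C@@H]2C[C@H](C(C)(C)O)CC[C@]21C
F4 | step 4 | ethyl 11-hydroxy-3-oxoeudesm-4-ene-1α-carboxylate | CCOC(=O)[C@H]1CC(=O)C(C)=C2C[C@H](C(C)(C)O)CC[C@]21C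
F5 | step 4 | ethyl 11-hydroxy-3-oxoeudesma-1,4-diene-1-carboxylate | CCOC(=O)C1=CC(=O)C(C)=C2C[C@H](C(C)(C)O)CC[C@]21C
F6 | step 7 | ethyl 3β-formyloxy-11-hydroxyeudesm-4-ene-1β-carboxylate | CCOC(=O)[C@@H]1C[C@H](OC=O)C(C)=C2C[C@H](C(C)(C)O)CC[C@]21C
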